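## Retrosynthetic overview

1. Last C–C bond: Negishi C(sp2)–C(sp3) coupling of a homoallylic zinc reagent (fragment C, the C16 trimethylcyclohexenyl half) with a (Z)-vinyl iodide that already carries the finished butenolide (fragments A + B); then global desilylation.
2. Butenolide: ring-closing metathesis of the acrylate of an (S)-2-methylene-1,3-diol mono-silyl ether, run before the coupling so that the only other alkene present is an inert iodoalkene.
3. (S) centre: SAMP-hydrazone alkylation of 2,2-dimethyl-1,3-dioxan-5-one (fragment A, from TRIS) with a (Z)-4-bromo-2-iodobutenyl silyl ether (fragment B, from but-2-yne-1,4-diol by trans-hydroalumination/iodination).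
4. Fragment C from β-ionone: 1,4-reduction, methyl ketone to alkyne, Zr-catalysed carboalumination/oxirane opening (sets the E alkene), iodide.
5. Ring order: the cyclohexene ring is bought with β-ionone; the butenolide is the only ring made (step 13).

Assumption: reagents named without a number (SAMP, silyl chlorides, acryloyl chloride, oxirane, AlMe3 and the like) are bought; only 1, 5 and 18 count as starting materials.

## Route

**Step 1**
Reactants: 1 tris(hydroxymethyl)aminomethane hydrochloride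
Product: 2 (5-amino-2,2-dimethyl-1,3-dioxan-5-yl)methanol
Conditions: 2,2-dimethoxypropane, p-TsOH·H2O (cat.), DMF, rt; then Et3N
Reagents that add atoms: 2,2-dimethoxypropane COC(C)(C)OC
Why: Acid-catalysed transacetalisation (acetonide formation) ties two of the three hydroxymethyl groups into a 1,3-dioxane while the protonated amine stays inert.

**Step 2**
Reactants: 2 (5-amino-2,2-dimethyl-1,3-dioxan-5-yl)methanol
Product: 3 2,2-dimethyl-1,3-dioxan-5-one
Conditions: NaIO4, KH2PO4, H2O, 0 °C to rt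
Reagents that add atoms: water O
Why: Periodate cleavage of the 1,2-amino alcohol (Malaprade-type) excises the hydroxymethyl carbon as formaldehyde and the resulting imine hydrolyses to the ketone.

**Step 3**
Reactants: 3 2,2-dimethyl-1,3-dioxan-5-one
Product: 4 (S)-N-(2,2-dimethyl-1,3-dioxan-5-ylidene)-2-(methoxymethyl)pyrrolidin-1-amine (SAMP hydrazone of 3)
Conditions: SAMP, benzene, reflux, Dean–Stark
Reagents that add atoms: (S)-1-amino-2-(methoxymethyl)pyrrolidine (SAMP) COC[C@@H]1CCCN1N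
Why: Condensation of the ketone with the chiral hydrazine gives the Enders hydrazone, the auxiliary that controls the alkylation.

**Step 4**
Reactants: 5 but-2-yne-1,4-diol
Product: 6 4-[(tert-butyldiphenylsilyl)oxy]but-2-yn-1-ol
Conditions: TBDPSCl (1 equiv), 5 (3 equiv), imidazole, DMF, 0 °C to rt
Reagents that add atoms: tert-butyl(chloro)diphenylsilane CC(C)(C)[Si](Cl)(c1ccccc1)c1ccccc1
Why: Statistical monosilylation of a symmetrical diol used in excess gives the mono-TBDPS ether.

**Step 5**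
Reactants: 6 4-[(tert-butyldiphenylsilyl)oxy]but-2-yn-1-ol
Product: 8 (Z)-4-[(tert-butyldiphenylsilyl)oxy]-3-iodobut-2-en-1-ol, via sodium alkenylaluminate 7 (not isolated)
Conditions: NaAlH2(OCH2CH2OMe)2, THF, 0 °C to rt; then I2, THF, −78 °C to rt; aq. Na2S2O3
Reagents that add atoms: iodine II
Why: Hydroxyl-directed trans-hydroalumination of the propargylic alcohol puts aluminium on the distal alkyne carbon and iodinolysis with retention gives the (Z)-vinyl iodide, which fixes the geometry of the future hydroxymethyl-bearing alkene.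

**Step 6**
Reactants: 8 (Z)-4-[(tert-butyldiphenylsilyl)oxy]-3-iodobut-2-en-1-ol
Product: 9 (Z)-[(4-bromo-2-iodobut-2-en-1-yl)oxy](tert-butyl)diphenylsilane
Conditions: CBr4, PPh3, CH2Cl2, 0 °C
Reagents that add atoms: carbon tetrabromide BrC(Br)(Br)Br
Why: Appel bromination converts the primary allylic alcohol into the bromide by SN2 displacement without touching the vinyl iodide or its geometry.

**Step 7**
Reactants: 4 SAMP hydrazone of 2,2-dimethyl-1,3-dioxan-5-one; 9 (Z)-[(4-bromo-2-iodobut-2-en-1-yl)oxy](tert-butyl)diphenylsilane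
Product: 11 SAMP hydrazone of (S)-4-{(Z)-4-[(tert-butyldiphenylsilyl)oxy]-3-iodobut-2-en-1-yl}-2,2-dimethyl-1,3-dioxan-5-one, via lithium azaenolate 10 (not isolated)
Conditions: t-BuLi (1.05 equiv), THF, −78 °C; then 9, −100 °C to rt
Reagents that add atoms: none
Why: Enders SAMP-hydrazone alkylation, in which the chelated lithium azaenolate is alkylated by the allylic bromide (SN2) on the face remote from the methoxymethyl arm, sets the (S) centre that becomes C5 of the butenolide.

**Step 8**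
Reactants: 11 alkylated SAMP hydrazone
Product: 12 (S)-4-{(Z)-4-[(tert-butyldiphenylsilyl)oxy]-3-iodobut-2-en-1-yl}-2,2-dimethyl-1,3-dioxan-5-one
Conditions: sat. aq. oxalic acid, Et2O, rt
Reagents that add atoms: water O
Why: Mild two-phase acid hydrolysis of the hydrazone regenerates the ketone without epimerising the α-centre or cleaving the acetonide and returns the auxiliary.

**Step 9**
Reactants: 12 (S)-4-substituted 2,2-dimethyl-1,3-dioxan-5-one
Product: 13 (S)-4-{(Z)-4-[(tert-butyldiphenylsilyl)oxy]-3-iodobut-2-en-1-yl}-2,2-dimethyl-5-methylidene-1,3-dioxane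
Conditions: Ph3PCH3Br, KN(SiMe3)2, THF, 0 °C; then 12, −78 to 0 °C
Reagents that add atoms: methyltriphenylphosphonium bromide C[P+](c1ccccc1)(c1ccccc1)c1ccccc1.[Br-]
Why: Wittig methylenation with the small salt-free ylide at low temperature is faster than enolisation, so the adjacent stereocentre is kept.

**Step 10**
Reactants: 13 (S)-5-methylidene-1,3-dioxane
Product: 14 (3S,5Z)-7-[(tert-butyldiphenylsilyl)oxy]-6-iodo-2-methylidenehept-5-ene-1,3-diol
Conditions: PPTS (0.2 equiv), MeOH, rt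
Reagents that add atoms: none
Why: Acid-catalysed transacetalisation to methanol removes the acetonide while the TBDPS ether and vinyl iodide are stable.

**Step 11**
Reactants: 14 (3S,5Z)-diol
Product: 15 (3S,5Z)-1-[(tert-butyldimethylsilyl)oxy]-7-[(tert-butyldiphenylsilyl)oxy]-6-iodo-2-methylidenehept-5-en-3-ol
Conditions: TBSCl (1.05 equiv), imidazole, CH2Cl2, −20 to 0 °C
Reagents that add atoms: tert-butyl(chloro)dimethylsilane CC(C)(C)[Si](C)(C)Cl
Why: Selective silylation works because the primary allylic hydroxyl reacts much faster than the hindered secondary one.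

**Step 12**
Reactants: 15 (3S,5Z)-mono-TBS alcohol
Product: 16 (3S,5Z)-1-[(tert-butyldimethylsilyl)oxy]-7-[(tert-butyldiphenylsilyl)oxy]-6-iodo-2-methylidenehept-5-en-3-yl prop-2-enoate
Conditions: acryloyl chloride, iPr2NEt, DMAP (cat.), CH2Cl2, −20 to 0 °C
Reagents that add atoms: acryloyl chloride C=CC(=O)Cl
Why: O-Acylation of the secondary alcohol installs the second alkene for metathesis and leaves the carbinol configuration untouched.

**Step 13**
Reactants: 16 acrylate
Product: 17 (S)-4-{[(tert-butyldimethylsilyl)oxy]methyl}-5-{(Z)-4-[(tert-butyldiphenylsilyl)oxy]-3-iodobut-2-en-1-yl}furan-2(5H)-one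
Conditions: second-generation Grubbs catalyst RuCl2(=CHPh)(H2IMes)(PCy3) (10 mol%), CH2Cl2 (0.005 M), reflux
Reagents that add atoms: none
Why: Ring-closing metathesis between the acrylate and the 1,1-disubstituted alkene closes the butenolide with loss of ethylene, the hindered iodoalkene being inert to the ruthenium carbene and the stereocentre not involved.

**Step 14**
Reactants: 18 β-ionone, (E)-4-(2,6,6-trimethylcyclohex-1-en-1-yl)but-3-en-2-one
Product: 20 4-(2,6,6-trimethylcyclohex-1-en-1-yl)butan-2-one, via triethylsilyl enol ether 19 (not isolated)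
Conditions: Et3SiH (1.1 equiv), RhCl(PPh3)3 (0.5 mol%), neat, 50 °C; then K2CO3 (cat.), MeOH, rt
Reagents that add atoms: none
Why: Rhodium-catalysed 1,4-hydrosilylation of the enone, which leaves the twisted tetrasubstituted ring alkene alone, followed by methanolysis of the silyl enol ether gives the saturated ketone.

**Step 15**
Reactants: 20 4-(2,6,6-trimethylcyclohex-1-en-1-yl)butan-2-one
Product: 23 2-(but-3-yn-1-yl)-1,3,3-trimethylcyclohex-1-ene, via lithium enolate 21 (not isolated), via enol diethyl phosphate 22 (not isolated)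
Conditions: LiN(iPr)2 (1.05 equiv), THF, −78 °C; ClP(O)(OEt)2, −78 °C to rt; then LiN(iPr)2 (2.3 equiv), −78 °C to rt; H2O
Reagents that add atoms: none
Why: Negishi's methyl ketone to alkyne conversion proceeds by kinetic enolisation at the methyl group, O-phosphorylation and base-induced elimination of diethyl phosphate.

**Step 16**
Reactants: 23 2-(but-3-yn-1-yl)-1,3,3-trimethylcyclohex-1-ene
Product: 26 (E)-4-methyl-6-(2,6,6-trimethylcyclohex-1-en-1-yl)hex-3-en-1-ol, via alkenyldimethylalane 24 (not isolated), via lithium alkenylalanate 25 (not isolated)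
Conditions: AlMe3 (2 equiv), Cp2ZrCl2 (0.25 equiv), ClCH2CH2Cl, rt; volatiles removed; n-BuLi (1 equiv), THF/hexane, −78 to 0 °C; oxirane, −78 °C to rt; aq. work-up
Reagents that add atoms: trimethylaluminium C[Al](C)C; oxirane C1CO1
Why: Zirconium-catalysed syn-carboalumination (Negishi) adds methyl and aluminium across the terminal alkyne with complete E control, and the derived alanate opens oxirane to the homoallylic alcohol.

**Step 17**
Reactants: 26 (E)-homoallylic alcohol
Product: 27 (E)-2-(6-iodo-3-methylhex-3-en-1-yl)-1,3,3-trimethylcyclohex-1-ene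
Conditions: I2, PPh3, imidazole, CH2Cl2, 0 °C to rt
Reagents that add atoms: iodine II
Why: Appel-type iodination converts the primary alcohol into the iodide by SN2 displacement.

**Step 18**
Reactants: 27 (E)-homoallylic iodide; 17 butenolide vinyl iodide
Product: 29 (S)-4-{[(tert-butyldimethylsilyl)oxy]methyl}-5-[(2E,6E)-3-{[(tert-butyldiphenylsilyl)oxy]methyl}-7-methyl-9-(2,6,6-trimethylcyclohex-1-en-1-yl)nona-2,6-dien-1-yl]furan-2(5H)-one, via alkylzinc iodide 28 (not isolated)
Conditions: 27 (1.6 equiv), Zn dust (activated by BrCH2CH2Br/Me3SiCl), LiCl, THF, 40 °C; then 17, Pd(dppf)Cl2 (5 mol%), THF/NMP, 40 °C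
Reagents that add atoms: none
Why: Negishi cross-coupling of the base-free alkylzinc iodide with the vinyl iodide proceeds with retention of alkene geometry, and the butenolide with its epimerisable C5–H survives the neutral conditions.

**Step 19**
Reactants: 29 bis-silyl ether
Product: 30 (S)-4-(hydroxymethyl)-5-[(2E,6E)-3-(hydroxymethyl)-7-methyl-9-(2,6,6-trimethylcyclohex-1-en-1-yl)nona-2,6-dien-1-yl]furan-2(5H)-one
Conditions: HF·pyridine, pyridine, THF, 0 °C to rt
Reagents that add atoms: none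
Why: Fluoride-mediated cleavage of both silyl ethers under buffered acidic conditions neither epimerises the butenolide nor isomerises the alkenes.

## Compound list

1 | tris(hydroxymethyl)aminomethane hydrochloride | Cl.NC(CO)(CO)CO | starting material
2 | (5-amino-2,2-dimethyl-1,3-dioxan-5-yl)methanol | CC1(C)OCC(N)(CO)CO1 | intermediate
3 | 2,2-dimethyl-1,3-dioxan-5-one | CC1(C)OCC(=O)CO1 | intermediate
4 | SAMP hydrazone of 3 | COC[C@@H]1CCCN1N=C1COC(C)(C)OC1 | intermediate
5 | but-2-yne-1,4-diol | OCC#CCO | starting material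
6 | 4-[(tert-butyldiphenylsilyl)oxy]but-2-yn-1-ol | OCC#CCO[Si](c1ccccc1)(c1ccccc1)C(C)(C)C | intermediate
7 | sodium alkenylaluminate (cyclic, Al on C3 and on the alkoxide O) | [Na+].COCCO[Al-]1(OCCOC)OCC=C1CO[Si](c1ccccc1)(c1ccccc1)C(C)(C)C | intermediate (not isolated)
8 | (Z)-4-[(tert-butyldiphenylsilyl)oxy]-3-iodobut-2-en-1-ol | OC/C=C(\I)CO[Si](c1ccccc1)(c1ccccc1)C(C)(C)C | intermediate
9 | (Z)-[(4-bromo-2-iodobut-2-en-1-yl)oxy](tert-butyl)diphenylsilane | BrC/C=C(\I)CO[Si](c1ccccc1)(c1ccccc1)C(C)(C)C | intermediate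
10 | lithium azaenolate of 4 | [Li+].COC[C@@H]1CCCN1[N-]C1=COC(C)(C)OC1 | intermediate (not isolated)
11 | SAMP hydrazone of 12 (C4 of the dioxane S) | COC[C@@H]1CCCN1N=C1COC(C)(C)O[C@H]1C/C=C(\I)CO[Si](c1ccccc1)(c1ccccc1)C(C)(C)C | intermediate
12 | (S)-4-{(Z)-4-[(tert-butyldiphenylsilyl)oxy]-3-iodobut-2-en-1-yl}-2,2-dimethyl-1,3-dioxan-5-one | CC1(C)OCC(=O)[C@H](C/C=C(\I)CO[Si](c2ccccc2)(c2ccccc2)C(C)(C)C)O1 | intermediate
13 | (S)-4-{(Z)-4-[(tert-butyldiphenylsilyl)oxy]-3-iodobut-2-en-1-yl}-2,2-dimethyl-5-methylidene-1,3-dioxane | CC1(C)OCC(=C)[C@H](C/C=C(\I)CO[Si](c2ccccc2)(c2ccccc2)C(C)(C)C)O1 | intermediate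
14 | (3S,5Z)-7-[(tert-butyldiphenylsilyl)oxy]-6-iodo-2-methylidenehept-5-ene-1,3-diol | OCC(=C)[C@@H](O)C/C=C(\I)CO[Si](c1ccccc1)(c1ccccc1)C(C)(C)C | intermediate
15 | (3S,5Z)-1-[(tert-butyldimethylsilyl)oxy]-7-[(tert-butyldiphenylsilyl)oxy]-6-iodo-2-methylidenehept-5-en-3-ol | CC(C)(C)[Si](C)(C)OCC(=C)[C@@H](O)C/C=C(\I)CO[Si](c1ccccc1)(c1ccccc1)C(C)(C)C | intermediate
16 | acrylate of 15 | CC(C)(C)[Si](C)(C)OCC(=C)[C@@H](OC(=O)C=C)C/C=C(\I)CO[Si](c1ccccc1)(c1ccccc1)C(C)(C)C | intermediate
17 | (S)-4-{[(tert-butyldimethylsilyl)oxy]methyl}-5-{(Z)-4-[(tert-butyldiphenylsilyl)oxy]-3-iodobut-2-en-1-yl}furan-2(5H)-one | CC(C)(C)[Si](C)(C)OCC1=CC(=O)O[C@H]1C/C=C(\I)CO[Si](c2ccccc2)(c2ccccc2)C(C)(C)C | intermediate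
18 | β-ionone | CC1=C(/C=C/C(C)=O)C(C)(C)CCC1 | starting material
19 | triethylsilyl enol ether of 20 (E/Z mixture) | CC1=C(CC=C(C)O[Si](CC)(CC)CC)C(C)(C)CCC1 | intermediate (not isolated)
20 | 4-(2,6,6-trimethylcyclohex-1-en-1-yl)butan-2-one (dihydro-β-ionone) | CC1=C(CCC(C)=O)C(C)(C)CCC1 | intermediate
21 | lithium enolate of 20 (methyl side) | [Li+].[O-]C(=C)CCC1=C(C)CCCC1(C)C | intermediate (not isolated)
22 | diethyl 4-(2,6,6-trimethylcyclohex-1-en-1-yl)but-1-en-2-yl phosphate | CCOP(=O)(OCC)OC(=C)CCC1=C(C)CCCC1(C)C | intermediate (not isolated)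
23 | 2-(but-3-yn-1-yl)-1,3,3-trimethylcyclohex-1-ene | CC1=C(CCC#C)C(C)(C)CCC1 | intermediate
24 | (E)-dimethyl[2-methyl-4-(2,6,6-trimethylcyclohex-1-en-1-yl)but-1-en-1-yl]alane | CC1=C(CC/C(C)=C/[Al](C)C)C(C)(C)CCC1 | intermediate (not isolated)
25 | lithium butyl(dimethyl)[(E)-alkenyl]alanate from 24 | [Li+].CCCC[Al-](C)(C)/C=C(\C)CCC1=C(C)CCCC1(C)C | intermediate (not isolated)
26 | (E)-4-methyl-6-(2,6,6-trimethylcyclohex-1-en-1-yl)hex-3-en-1-ol | CC1=C(CC/C(C)=C/CCO)C(C)(C)CCC1 | intermediate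
27 | (E)-2-(6-iodo-3-methylhex-3-en-1-yl)-1,3,3-trimethylcyclohex-1-ene | CC1=C(CC/C(C)=C/CCI)C(C)(C)CCC1 | intermediate
28 | [(E)-4-methyl-6-(2,6,6-trimethylcyclohex-1-en-1-yl)hex-3-en-1-yl]zinc iodide | CC1=C(CC/C(C)=C/CC[Zn]I)C(C)(C)CCC1 | intermediate (not isolated)
29 | bis-silyl ether of the target (TBS on the butenolide CH2O, TBDPS on the chain CH2O) | CC1=C(CC/C(C)=C/CC/C(=C\C[C@@H]2OC(=O)C=C2CO[Si](C)(C)C(C)(C)C)CO[Si](c2ccccc2)(c2ccccc2)C(C)(C)C)C(C)(C)CCC1 | intermediate
30 | (S)-4-(hydroxymethyl)-5-[(2E,6E)-3-(hydroxymethyl)-7-methyl-9-(2,6,6-trimethylcyclohex-1-en-1-yl)nona-2,6-dien-1-yl]furan-2(5H)-one | CC1=C(CC/C(C)=C/CC/C(=C\C[C@@H]2OC(=O)C=C2CO)CO)C(C)(C)CCC1 | target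

## Count and risks

Total steps: 19. Longest linear sequence: 12 steps (1–3, 7–13, 18, 19; the path 4–6, 7–13, 18, 19 is equally long), which is 12/19 of the total.

**Step 7 (SAMP alkylation).** It sets the only stereocentre, with a functionalised allylic bromide that could lower the selectivity, and the centre could erode on hydrazone cleavage. The fallback sets out from ketone 3 and bromide 9 and comes back at alcohol 15; it makes the racemate and resolves it. Ketone 3 is condensed with 1,1-dimethylhydrazine to the N,N-dimethylhydrazone of 2,2-dimethyl-1,3-dioxan-5-one F1. Deprotonation (LiN(iPr)2, THF, −78 °C) and alkylation with 9 give the racemic alkylated dimethylhydrazone F2. Aqueous oxalic acid gives the racemic ketone F3. Wittig methylenation as in step 9 gives the racemic methylidene dioxane F4, PPTS/MeOH the racemic diol F5, and TBSCl/imidazole the racemic mono-TBS alcohol F6. Sharpless kinetic resolution (Ti(OiPr)4, D-(−)-diisopropyl tartrate, t-BuOOH, 4 Å sieves, CH2Cl2, −20 °C, about 55–60% conversion) epoxidises the (R)-enantiomer to the erythro (R,R)-epoxy alcohol F7 and leaves (S)-15.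

**Step 13 (RCM).** The acrylate and the hindered 1,1-disubstituted alkene must form a trisubstituted butenolide alkene, which can be slow and can outlast the catalyst. The fallback sets out from ketone 12 and comes back at butenolide 17; it closes the ring by an intramolecular aldol-type (Horner–Wadsworth–Emmons) condensation. AcOH/THF/H2O removes the acetonide to give the (S)-1,3-dihydroxy ketone F8. TBSCl/imidazole at −20 °C gives the primary TBS ether F9. Diethylphosphonoacetic acid with DCC and catalytic DMAP gives the phosphonoacetate ester F10. LiCl/iPr2NEt in MeCN adds the phosphonate carbanion to the ketone and eliminates diethyl phosphate to give 17.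

**Step 18 (Negishi coupling).** After oxidative addition, the vinylpalladium species of 17 can add across the butenolide alkene or be reduced before it meets the alkylzinc. The fallback sets out from alcohol 15 and iodide 27 and comes back at bis-silyl ether 29; it couples before the butenolide exists. Iodide 27 is treated with t-BuLi (Et2O, −78 °C) and B-methoxy-9-BBN to give the lithium alkyl(methoxy)-9-BBN borinate F11. B-alkyl Suzuki–Miyaura coupling with 15 (Pd(dppf)Cl2, AsPh3, Cs2CO3, DMF/H2O, rt) gives the coupled (S)-dienol F12. Acryloyl chloride/iPr2NEt gives the acrylate F13. Ring-closing metathesis as in step 13 gives 29; the weak point is that ring closure must prefer the 1,1-disubstituted alkene over the more hindered homoallylic trisubstituted one.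

## Further compounds

F1 | step 7 | N,N-dimethylhydrazone of 2,2-dimethyl-1,3-dioxan-5-one | CN(C)N=C1COC(C)(C)OC1
F2 | step 7 | racemic alkylated dimethylhydrazone | CN(C)N=C1COC(C)(C)OC1C/C=C(\I)CO[Si](c1ccccc1)(c1ccccc1)C(C)(C)C
F3 | step 7 | racemic 4-{(Z)-4-[(tert-butyldiphenylsilyl)oxy]-3-iodobut-2-en-1-yl}-2,2-dimethyl-1,3-dioxan-5-one | CC1(C)OCC(=O)C(C/C=C(\I)CO[Si](c2ccccc2)(c2ccccc2)C(C)(C)C)O1
F4 | step 7 | racemic 5-methylidene dioxane | CC1(C)OCC(=C)C(C/C=C(\I)CO[Si](c2ccccc2)(c2ccccc2)C(C)(C)C)O1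
F5 | step 7 | racemic (Z)-7-[(tert-butyldiphenylsilyl)oxy]-6-iodo-2-methylidenehept-5-ene-1,3-diol | OCC(=C)C(O)C/C=C(\I)CO[Si](c1ccccc1)(c1ccccc1)C(C)(C)C
F6 | step 7 | racemic mono-TBS alcohol | CC(C)(C)[Si](C)(C)OCC(=C)C(O)C/C=C(\I)CO[Si](c1ccccc1)(c1ccccc1)C(C)(C)C
F7 | step 7 | (1R,3Z)-1-[(2R)-2-{[(tert-butyldimethylsilyl)oxy]methyl}oxiran-2-yl]-5-[(tert-butyldiphenylsilyl)oxy]-4-iodopent-3-en-1-ol | CC(C)(C)[Si](C)(C)OC[C@]1(CO1)[C@H](O)C/C=C(\I)CO[Si](c1ccccc1)(c1ccccc1)C(C)(C)C
F8 | step 13 | (3S,5Z)-7-[(tert-butyldiphenylsilyl)oxy]-1,3-dihydroxy-6-iodohept-5-en-2-one | OCC(=O)[C@@H](O)C/C=C(\I)CO[Si](c1ccccc1)(c1ccccc1)C(C)(C)C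
F9 | step 13 | (3S,5Z)-1-[(tert-butyldimethylsilyl)oxy]-7-[(tert-butyldiphenylsilyl)oxy]-3-hydroxy-6-iodohept-5-en-2-one | CC(C)(C)[Si](C)(C)OCC(=O)[C@@H](O)C/C=C(\I)CO[Si](c1ccccc1)(c1ccccc1)C(C)(C)C
F10 | step 13 | (diethoxyphosphoryl)acetate ester of F9 | CC(C)(C)[Si](C)(C)OCC(=O)[C@@H](OC(=O)CP(=O)(OCC)OCC)C/C=C(\I)CO[Si](c1ccccc1)(c1ccccc1)C(C)(C)C
F11 | step 18 | lithium [(E)-4-methyl-6-(2,6,6-trimethylcyclohex-1-en-1-yl)hex-3-en-1-yl](methoxy)-9-borabicyclo[3.3.1]nonane borinate | [Li+].CO[B-]1(CC/C=C(\C)CCC2=C(C)CCCC2(C)C)C2CCCC1CCC2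
F12 | step 18 | (3S,5E,9E)-1-[(tert-butyldimethylsilyl)oxy]-6-{[(tert-butyldiphenylsilyl)oxy]methyl}-10-methyl-2-methylidene-12-(2,6,6-trimethylcyclohex-1-en-1-yl)dodeca-5,9-dien-3-ol | CC1=C(CC/C(C)=C/CC/C(=C\C[C@H](O)C(=C)CO[Si](C)(C)C(C)(C)C)CO[Si](c2ccccc2)(c2ccccc2)C(C)(C)C)C(C)(C)CCC1
F13 | step 18 | acrylate of F12 | CC1=C(CC/C(C)=C/CC/C(=C\C[C@H](OC(=O)C=C)C(=C)CO[Si](C)(C)C(C)(C)C)CO[Si](c2ccccc2)(c2ccccc2)C(C)(C)C)C(C)(C)CCC1
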